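The runs are calculated for an exercise; noise was put on by code.

Time adds little to the monomer in chains in the midnight run, which reads 25.6% at 0.667 min and 28.9% at 4.00 min, while the free monomer falls from 63.5% to 38.7%.

| flask | free monomer | transfer agent | initiator | remark | time |
|---|---|---|---|---|---|
| autumn | 0.060 M | 0.010 M | 0.26 mM | run made earlier |  |
| midnight | 0.060 M | 0.097 M | 0.26 mM | run made earlier |  |
| zeta | 0.060 M | 0.160 M | 0.26 mM |  | 5.0 min |
| theta | 0.060 M | 0.0180 M | 0.26 mM |  | 5.0 min |
| epsilon | 0.060 M | 0.0540 M | 0.26 mM |  | 5.0 min |

| run | time / min | monomer in chains / % | free monomer / % |
|---|---|---|---|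
| autumn | 0.250 | 21.5 | 73.1 |
| autumn | 0.667 | 45.2 | 45.9 |
| autumn | 1.33 | 63.0 | 24.8 |
| autumn | 2.00 | 72.3 | 16.1 |
| autumn | 2.50 | 76.7 | 11.8 |
| autumn | 4.00 | 81.0 | 5.9 |
| midnight | 0.667 | 25.6 | 63.5 |
| midnight | 1.33 | 26.6 | 55.7 |
| midnight | 2.00 | 27.8 | 49.6 |
| midnight | 2.50 | 28.8 | 46.8 |
| midnight | 3.00 | 27.9 | 43.6 |
| midnight | 4.00 | 28.9 | 38.7 |

(readings scatter by 0.5 percentage points)

- which of these there is most of at the end, counted by the free monomer in it, zeta (monomer in chains / free monomer)
- which of these there is most of at the end, counted by the free monomer in it, theta (monomer in chains / free monomer)
- which of these there is most of at the end, counted by the free monomer in it, epsilon (monomer in chains / free monomer)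
- how much there is at the end of the one of these that leads, in percent of the free monomer charged: zeta
- how much there is at the end of the one of these that leads, in percent of the free monomer charged: theta
- how much there is at the end of the one of these that leads, in percent of the free monomer charged: epsilon

- a species is counted by the free monomer in it: one homo dimer counts as two
- steps under discussion: living end + transfer agent -> dead chain; free monomer + initiator -> living end + monomer in chains; 2 free monomer -> homo dimer; free monomer + living end -> monomer in chains + living end

I read this as a burst: living ends grow chains and die on a transfer agent charged far above the initiator, a pseudo-first-order death. Growth therefore cuts the free monomer by a factor e^R, where the reach R equals B/c_T and c_T is the transfer agent charge. The last midnight plateau reading gives 0.0331 M; this B is the reach constant, the transfer agent charge at which growth takes a reach of one before the living ends die. The ceiling on chains is then 1 − e^(−R).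

B must be good: the previous plateau reading, 27.9%, would move the epsilon ceiling from 45.8% to 44.4%. The homo dimer rate matters for free monomer: with x the free fraction, t the time and b the steady rise of 1/x that homo dimer brings once the living ends have stopped mattering, I take 1/x = e^R + bt, and the midnight tail reads b as 0.284 /min. In zeta, bt is 1.42, more than e^R at 1.23. For chains I treat what the ceiling omits as a correction. The autumn run reads 81.0% at 4.00 min against a ceiling of 96.3%, a shortfall that lumps homo dimer together with chains still rising at that reading, and I let it scale as 1/c_T, which gives 0.00159 M as its constant W. The factor on the ceiling is 1 − W/c_T, a loss of 0.995% in zeta but 8.85% in theta.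

I commit to zeta with free monomer at 37.7%, above chains at 18.5%. For theta I expect chains at 76.6%, and for epsilon chains at 44.5%. The forecast says free monomer at 36% for zeta, monomer in chains at 72% for theta and monomer in chains at 43% for epsilon, on the ground that “The decay therefore scales with transfer agent”. My figures stand above the forecast's in zeta, theta and epsilon, with the same leader in each.

The flask gives free monomer at 38.1% in zeta, monomer in chains at 73.8% in theta and monomer in chains at 43.1% in epsilon, so the forecast stands.

    living end + transfer agent → dead chain (kL = 0.540 /M/s)
    free monomer + initiator → living end + monomer in chains (k = 18.0 /M/s)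
    2 free monomer → homo dimer (k = 0.0380 /M/s)
    free monomer + living end → monomer in chains + living end, rate k4*[living end]*[free monomer] (k = 71.0 /M/s)

In theta at 0.531 min, a living end has a half-life of 1.2 min, longer than the 0.84 min of free monomer by growth, and the reach I reckoned from B for the whole of theta is 1.84. In the neighbour of theta charged with 4.4 × 10⁻⁴ M of initiator, B scales to 0.0560 M, the reach to 3.11, and the reckoning to 87.1% chains; the computed flask gives 88.0%.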